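(The runs stem from a simulated flask with made-up constants, noise included.)

The winter run levelled off higher than the dawn run, 27.4% against 24.6%, with the same loading of free catalyst, 10 mol%. The dawn run is the asked flask, followed so far.

common to all: free catalyst 10 mol%
- dawn: substrate 0.30 M; capture agent 0.30 M; temperature 25 °C; the very flask that is asked about, followed so far
- winter: substrate 0.15 M; capture agent 0.30 M; temperature 20 °C; run made earlier
- flask: substrate 0.30 M; capture agent 0.300 M; temperature 25 °C; time 6.0 h

| run | time / min | product / % |
|---|---|---|
| dawn | 15.0 | 24.6 |
| dawn | 30.0 | 25.0 |
| dawn | 60.0 | 24.2 |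
| dawn | 120 | 24.7 |
| dawn | 240 | 24.6 |
| winter | 15.0 | 22.0 |
| winter | 30.0 | 26.6 |
| winter | 50.0 | 27.4 |
| winter | 60.0 | 27.3 |
| winter | 80.0 | 27.5 |

(scatter of a reading: 0.5 percentage points)

* product, in percent of the substrate first charged, at 6.0 h
* the remedy with the largest gain of product, or "none" below 2 percentage points (Friday's / Tuesday's / Wednesday's / Sunday's / none)
* product present, with what was taken out counted in, in percent of the substrate first charged, after Friday's
* product present, with what was taken out counted in, in percent of the substrate first charged, after Tuesday's

- Friday's: at 6.0 h add free catalyst, 100% of the amount charged, then wait 3.0 h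
- Tuesday's: change nothing and wait 3.0 h more
- Wednesday's: at 6.0 h take out 90% of the product then present, then wait 3.0 h
- Sunday's: at 6.0 h raise the temperature by 20 K, then wait 3.0 h

- removed product is counted in
- what was read earlier has a scatter of 0.5 percentage points, one standard deviation
- what may be going on: catalyst intermediate <-> free catalyst + product; substrate + free catalyst -> spent catalyst; substrate + free catalyst -> catalyst intermediate; catalyst intermediate + capture agent -> trapped intermediate
- additions bring no volume worth counting

Logarithms to base ten show which numbers must be known well.

Time: the dawn readings span 1.20 decades, yet differ by 0.8 percentage points at most, so the clock need not be known well.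

Scatter: one reading off by 0.5 points shifts the logarithm of product by 0.00874.

Charge: from winter to dawn, substrate and free catalyst rise together by 0.301 decades, with a temperature step mixed in, and the plateau falls by 0.0468.

Loading: if each catalyst makes a fixed number of turnovers, product follows the loading decade for decade, so this number must be known well, together with the count itself:

log(product per catalyst) = log(24.6%) − log(10 mol%) = −0.609 + 1.00 = 0.391, so 2.46 turnovers

This is the turnover count, the field's turnover number: product made per catalyst charged. The winter run reads 2.74. This reckoning takes 24.6% for now and after Tuesday's, and no gain from Wednesday's or Sunday's. For Friday's, it holds the fresh charge at the same count: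

24.6% + 2.46 × 10.0% = 49.2%

The forecast gave 24.6%, 24.6% after Tuesday's and 48.8% after Friday's, so Friday's, on the ground that “no active catalyst remains”. Its Friday figure stands lower than this reckoning's 49.2%.

The simulation gives 24.5%, 24.5% after Tuesday's and 30.9% after Friday's, so Friday's is best, with a gain of 6.4 points. Wednesday's gains 0 points and Sunday's 0 points.

    catalyst intermediate ⇌ free catalyst + product (K = 1.90 M, k = 220 min⁻¹, Ea = 71.0 kJ mol⁻¹, ΔH = −50.0 kJ mol⁻¹)
    substrate + free catalyst → spent catalyst (k = 0.160 M⁻¹ min⁻¹, Ea = 56.0 kJ mol⁻¹)
    substrate + free catalyst → catalyst intermediate (k = 2.70 M⁻¹ min⁻¹, Ea = 47.0 kJ mol⁻¹)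
    catalyst intermediate + capture agent → trapped intermediate (k = 23.0 M⁻¹ min⁻¹, Ea = 45.0 kJ mol⁻¹)
    (constants at 25 °C)

In the asked flask, the second charge added 6.4 points, which is 0.637 turnovers per added catalyst, a quarter of the first charge's count of 2.46. This reckoning and the simulation part at this point, 49.2% against 30.9% after Friday's, and the count of 2.46 read from the first charge stands above the second charge's 0.637. The neighbour charged with 40 mol% of free catalyst tests the count again: 2.46 turnovers would give 98.5%. That neighbour reaches 33.7% at 360 min, a count of 0.842, with 26.3% of its substrate still there and free catalyst at 0%.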